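**Retrosynthetic overview**
- The target phenol comes from its methyl ether (6-MeO-BDE-47) by BBr3 demethylation.
- The two ring-A bromines come from NH2-directed dibromination of a 4-amino precursor; the amino group is then removed by diazotisation/H3PO2 (traceless director).
- The amino group comes from the nitro group of 2-(2,4-dibromophenoxy)-4-nitrophenol (O-methylation, then reduction).
- Key disconnection: ring A of that nitrophenol is built de novo by intermolecular aldol condensation of 1-(2,4-dibromophenoxy)propan-2-one with nitromalonaldehyde, followed by ring-closing aldol condensation and aromatisation.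
- Ring B is bought fully brominated (2,4-dibromophenol, alkylated with chloroacetone); ring A is the only ring formed, in the key step.

Assumption: the target has no stereocentre and no hindered axis, so it is achiral and the SMILES is taken as written.

**Route**

Step 1
Reactants: 1 2,4-dibromophenol; 2 chloroacetone (1-chloropropan-2-one)
Product: 3 1-(2,4-dibromophenoxy)propan-2-one
Conditions: K2CO3 (1.5 equiv), KI (0.1 equiv), acetone, reflux, 8 h
Reagents that add atoms: none
Why: Williamson ether synthesis in which the phenoxide of 1 displaces chloride from the SN2-reactive α-chloroketone (iodide catalysis), with no stereocentre formed.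

Step 2
Reactants: 4 mucobromic acid ((Z)-2,3-dibromo-4-oxobut-2-enoic acid, sold as its cyclic lactol form)
Product: 5 sodium nitromalonaldehyde monohydrate
Conditions: NaNO2 (3.7 equiv), H2O/EtOH, 54 °C, 1.5 h; then 0–5 °C, recrystallise from aq. EtOH (impact-sensitive solid: keep as the hydrate, handle behind a shield)
Reagents that add atoms: sodium nitrite [Na+].[O-]N=O; water O
Why: Established nitrite degradation of mucobromic acid, in which nitrite replaces a vinylic bromide by addition–elimination (vinylic nucleophilic substitution) and hydrolysis of the second C–Br with decarboxylation leaves the resonance-stabilised nitromalonaldehyde anion, which crystallises as its sodium salt.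

Step 3
Reactants: 3 1-(2,4-dibromophenoxy)propan-2-one; 5 sodium nitromalonaldehyde monohydrate
Product: 7 2-(2,4-dibromophenoxy)-4-nitrophenol, via acyclic nitrodienolate sodium salt 6 (not isolated)
Conditions: 3 (1.0 equiv), 5 (1.2 equiv), 1 M aq. NaOH (1.1 equiv), H2O/EtOH 1:1, 20 °C, dark, 3–5 d; then 2 M HCl to pH 2
Reagents that add atoms: none
Why: Double aldol condensation (Hill–Torrey nitrophenol synthesis) in which the methyl-side enolate of 3 condenses intermolecularly with one formyl group of 5 to forge the key C–C bond (6), the aryloxy-bearing α-carbon then closes onto the second formyl group by intramolecular aldol condensation, and loss of water with enolisation gives the aromatic nitrophenolate as a single regioisomer because 5 is symmetric; no stereocentre arises.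

Step 4
Reactants: 7 2-(2,4-dibromophenoxy)-4-nitrophenol
Product: 8 2,4-dibromo-1-(2-methoxy-5-nitrophenoxy)benzene
Conditions: MeI (1.5 equiv), K2CO3 (2 equiv), DMF, rt to 40 °C, 6 h
Reagents that add atoms: iodomethane CI
Why: Williamson O-methylation (SN2) of the acidic nitrophenol masks the OH as a robust methyl ether so that the later aniline nitrogen, not the phenol, controls bromination.

Step 5
Reactants: 8 2,4-dibromo-1-(2-methoxy-5-nitrophenoxy)benzene
Product: 9 3-(2,4-dibromophenoxy)-4-methoxyaniline
Conditions: Fe powder (5 equiv), AcOH/EtOH/H2O, 70 °C, 2 h; NaHCO3 work-up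
Reagents that add atoms: none
Why: Béchamp-type dissolving-metal nitro reduction with Fe/AcOH is chemoselective for the nitro group and leaves aryl C–Br bonds and both ethers untouched.

Step 6
Reactants: 9 3-(2,4-dibromophenoxy)-4-methoxyaniline
Product: 10 2,6-dibromo-3-(2,4-dibromophenoxy)-4-methoxyaniline
Conditions: NBS (2.05 equiv), DMF, 0 °C to rt, dark, 3 h
Reagents that add atoms: N-bromosuccinimide O=C1CCC(=O)N1Br
Why: Electrophilic aromatic bromination in which the free NH2 (para position blocked by OMe) directs both bromines to its two ortho positions, which are also ortho and para to the aryloxy oxygen and correspond to C3 and C5 of the target ring, while the dibrominated ring B and the position next to OMe are far less activated.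

Step 7
Reactants: 10 2,6-dibromo-3-(2,4-dibromophenoxy)-4-methoxyaniline
Product: 12 1,5-dibromo-2-(2,4-dibromophenoxy)-3-methoxybenzene, via arenediazonium hydrogen sulfate 11 (not isolated)
Conditions: NaNO2 (1.2 equiv), conc. H2SO4/AcOH, 0–10 °C, 1 h; then 50% aq. H3PO2 (10 equiv), Cu2O (cat.), 0 °C to rt, 12 h
Reagents that add atoms: none
Why: Diazotisation followed by hypophosphorous acid reduction (hydrodediazoniation, reductive deamination) removes the now redundant amino director by radical-chain hydrogen transfer, a classical process for weakly basic 2,6-dibromoanilines that does not touch C–Br bonds.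

Step 8
Reactants: 12 1,5-dibromo-2-(2,4-dibromophenoxy)-3-methoxybenzene
Product: 14 3,5-dibromo-2-(2,4-dibromophenoxy)phenol, via aryloxydibromoborane 13 (not isolated)
Conditions: BBr3 (1 M in CH2Cl2, 3 equiv), CH2Cl2, −78 °C to rt, 6 h; then ice/H2O
Reagents that add atoms: none
Why: Lewis-acid aryl methyl ether cleavage in which BBr3 coordinates the methoxy oxygen and bromide attacks the methyl group (SN2), the diaryl ether and aryl bromides being inert, and hydrolysis of borate 13 frees the phenol.

**Compound list**

1 | 2,4-dibromophenol | Oc1ccc(Br)cc1Br | starting material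
2 | chloroacetone (1-chloropropan-2-one) | CC(=O)CCl | starting material
3 | 1-(2,4-dibromophenoxy)propan-2-one | CC(=O)COc1ccc(Br)cc1Br | intermediate
4 | mucobromic acid ((Z)-2,3-dibromo-4-oxobut-2-enoic acid) | O=C/C(Br)=C(/Br)C(=O)O | starting material
5 | sodium nitromalonaldehyde monohydrate (symmetric delocalised anion) | [Na+].[O-]C=C(C=O)[N+](=O)[O-].O | intermediate
6 | sodium 6-(2,4-dibromophenoxy)-2-nitro-5-oxohexa-1,3-dien-1-olate (push–pull dienolate, E/Z forms interconvert) | [Na+].[O-]C=C(C=CC(=O)COc1ccc(Br)cc1Br)[N+](=O)[O-] | intermediate
7 | 2-(2,4-dibromophenoxy)-4-nitrophenol | Oc1ccc(cc1Oc1ccc(Br)cc1Br)[N+](=O)[O-] | intermediate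
8 | 2,4-dibromo-1-(2-methoxy-5-nitrophenoxy)benzene | COc1ccc(cc1Oc1ccc(Br)cc1Br)[N+](=O)[O-] | intermediate
9 | 3-(2,4-dibromophenoxy)-4-methoxyaniline | COc1ccc(N)cc1Oc1ccc(Br)cc1Br | intermediate
10 | 2,6-dibromo-3-(2,4-dibromophenoxy)-4-methoxyaniline | COc1cc(Br)c(N)c(Br)c1Oc1ccc(Br)cc1Br | intermediate
11 | 2,6-dibromo-3-(2,4-dibromophenoxy)-4-methoxybenzenediazonium hydrogen sulfate | COc1cc(Br)c([N+]#N)c(Br)c1Oc1ccc(Br)cc1Br.OS([O-])(=O)=O | intermediate
12 | 1,5-dibromo-2-(2,4-dibromophenoxy)-3-methoxybenzene (6-MeO-BDE-47) | COc1cc(Br)cc(Br)c1Oc1ccc(Br)cc1Br | intermediate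
13 | dibromo[3,5-dibromo-2-(2,4-dibromophenoxy)phenoxy]borane | BrB(Br)Oc1cc(Br)cc(Br)c1Oc1ccc(Br)cc1Br | intermediate
14 | 3,5-dibromo-2-(2,4-dibromophenoxy)phenol | Oc1cc(Br)cc(Br)c1Oc1ccc(Br)cc1Br | target

**Totals and risks**

Total step count: 8. Longest linear sequence: 7 steps (steps 1, 3, 4, 5, 6, 7, 8 from compound 1; the branch 4 → 5 of step 2 joins at step 3 and is equally long).

Steps most likely to fail:

Step 3 (double aldol benzannulation). Ketone 3 may self-condense or the sequence may stall at 6, and there is little precedent for aryloxyacetones in this reaction. The fallback gives up ring construction and makes the diaryl ether bond directly. It sets out from 1, which is coupled with commercial 2-iodo-1-methoxy-4-nitrobenzene (COc1ccc(cc1I)[N+](=O)[O-]) in a copper-catalysed Ullmann ether synthesis (CuI 10 mol %, picolinic acid 20 mol %, K3PO4, DMSO, 90 °C). The C–I bond reacts far faster than the C–Br bonds of 1. The product is 8 itself, where the fallback comes back to the route before step 5; no new compound is made on the way (F0).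

Step 6 (dibromination of 9). The second bromine must enter the crowded position between NH2 and the aryloxy group, and the electron-rich aniline may over-brominate or oxidise. The fallback drops late bromination and the amino director altogether and brings ring A in with both bromines in place. It sets out from 1, which displaces fluoride from commercial 3,5-dibromo-2-fluorobenzaldehyde (O=Cc1cc(Br)cc(Br)c1F) by SNAr activated by the ortho-formyl group (K2CO3, DMAc, 90 °C). This gives 3,5-dibromo-2-(2,4-dibromophenoxy)benzaldehyde F1. Baeyer–Villiger (Dakin-type) oxidation with mCPBA (KH2PO4, CH2Cl2, rt) converts it into 3,5-dibromo-2-(2,4-dibromophenoxy)phenyl formate F2. Mild hydrolysis (NaOH, MeOH/H2O, then HCl) comes back to the route at 14, the target.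

Step 7 (reductive deamination of 10). The hindered, weakly basic amine may diazotise incompletely, and the diazonium ion 11 may give phenol or azo by-products instead of clean H-transfer. The fallback splits the C–N to C–H change into halogenation and selective dehalogenation. It sets out from 10, which is diazotised as before (via 11) and quenched with aqueous KI (0 °C to rt) to give 1,3-dibromo-4-(2,4-dibromophenoxy)-2-iodo-5-methoxybenzene F3. Selective iodine–magnesium exchange (iPrMgCl·LiCl, THF, −40 °C; C–I exchanges much faster than C–Br) and protonation with MeOH at −40 °C give 12, where the fallback comes back to the route.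

**Further compounds**

F0 | step 3 | none | none
F1 | step 6 | 3,5-dibromo-2-(2,4-dibromophenoxy)benzaldehyde | O=Cc1cc(Br)cc(Br)c1Oc1ccc(Br)cc1Br
F2 | step 6 | 3,5-dibromo-2-(2,4-dibromophenoxy)phenyl formate | O=COc1cc(Br)cc(Br)c1Oc1ccc(Br)cc1Br
F3 | step 7 | 1,3-dibromo-4-(2,4-dibromophenoxy)-2-iodo-5-methoxybenzene | COc1cc(Br)c(I)c(Br)c1Oc1ccc(Br)cc1Br
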